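**Plan**

- Cuts: the C8 acetate and C11 angelate are removed first, then the C11–O bond. Ring B (C6–O–C12–C11–C7) is opened at C7–C11 together with the C8–O bond, the C6 carbinol is traced by Wharton transposition to a C8 enone, and ring A is cut at C5–C6 and C9–C10.
- Enabling feature: in ring A (C5–C10) the C6–C7–C8–C9 segment has heteroatoms on C6 and C8 in a 1,3-relationship, the pattern of a 1-amino-3-siloxybutadiene. The adjacent C5 (isopropenyl CH) and C10 (methyl, vinyl) map onto the trisubstituted alkene of a keto ester.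
- Forward: dienophile (1 step) and chiral diene (2 steps); [4+2] closes ring A; acetyl becomes isopropenyl, ester becomes vinyl, unmasking gives the enone; epoxidation and Wharton transposition move oxygen to C6; radical annulation closes ring B and oxygenates C8; lactone, C11 hydroxylation, angeloylation, acetylation.
- Stereochemistry: C5/C10 relative from the (E)-alkene, absolute from the (2R,5R)-diphenylpyrrolidine with acetyl-endo addition; C6 from epoxidation anti to the β groups on C5 and C10; C7 from the obligatory cis closure; C8 from oxygen capture anti to the new ring; C11 from convex-face enolate oxidation; the (Z)-ester from angelic anhydride.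

Key step: step 4

Convention: locants C5–C12 are those used above (ring A = C5–C10, ring B = C6–O–C12–C11–C7); β is the face of ring A that carries the C10 methyl group, α the opposite face.

Assumption: the (2R,5R) auxiliary is taken to steer the dienophile to the diene face anti to the phenyl group on the pyrrolidine carbon that lies syn to C7, which gives the 5β,10β series drawn for 9. If 9 showed the opposite sense, the (2S,5S) amine would be used with no other change.

**Route**

Step 1
Reactants: 1 methyl pyruvate; 2 1-(triphenylphosphoranylidene)propan-2-one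
Product: 3 methyl (E)-2-methyl-4-oxopent-2-enoate
Conditions: PhMe, 80 °C
Reagents that add atoms: none
Why: Wittig olefination of the activated keto carbonyl by a stabilised ylide; the (E) isomer (acetyl trans to ester) is expected to predominate and any (Z) isomer is removed by chromatography.

Step 2
Reactants: 4 (E)-4-methoxybut-3-en-2-one; 5 (2R,5R)-2,5-diphenylpyrrolidine
Product: 6 (E)-4-[(2R,5R)-2,5-diphenylpyrrolidin-1-yl]but-3-en-2-one
Conditions: MeOH, 50 °C
Reagents that add atoms: none
Why: Conjugate addition–elimination (amine exchange on a vinylogous ester) expels methanol and gives the thermodynamically favoured (E) vinylogous amide.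

Step 3
Reactants: 6 vinylogous amide
Product: 8 1-[(2R,5R)-2,5-diphenylpyrrolidin-1-yl]-3-(tert-butyldimethylsilyloxy)buta-1,3-diene, via potassium dienolate 7 (not isolated)
Conditions: KN(SiMe3)2, THF, −78 °C; then TBSCl, −78 °C → rt
Reagents that add atoms: tert-butyldimethylsilyl chloride, C[Si](C)(Cl)C(C)(C)C
Why: Kinetic deprotonation of the methyl ketone and O-silylation of the cross-conjugated enolate is the standard preparation of 1-amino-3-siloxybutadienes.

Step 4
Reactants: 8 aminosiloxydiene; 3 keto ester dienophile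
Product: 9 cycloadduct, methyl 5β-acetyl-6β-[(2R,5R)-2,5-diphenylpyrrolidin-1-yl]-10β-methyl-8-(tert-butyldimethylsilyloxy)cyclohex-7-ene-10α-carboxylate
Conditions: PhMe, 25 → 40 °C
Reagents that add atoms: none
Why: Concerted but strongly asynchronous [4+2] cycloaddition in which the nucleophilic unsubstituted diene terminus C9 bonds first to C10, the carbon β to the ketone (the stronger acceptor, while the α-methyl twists and weakens the ester), and C6 then bonds to C5; the closest known reaction type is the Diels–Alder reaction of 1-amino-3-siloxybutadienes carrying the C2-symmetric 2,5-diphenylpyrrolidine auxiliary with enones, enals and acrylates. Ring A is closed by this intermolecular cycloaddition from C6–C9 of the diene and C5/C10 of the alkene. C5 and C10 are related by suprafacial addition to the (E)-alkene (ester trans to acetyl, hence methyl cis to acetyl), C6 is set by the acetyl-endo transition state, and the absolute sense comes from the auxiliary, the dienophile adding anti to the phenyl group on the pyrrolidine carbon syn to C7. The step needs regiocontrol (ketone over ester, reinforced by the strong polarisation of the diene), endo control (ketone over ester, needed because ester-endo addition to the same diene face would give the enantiomeric C5/C10 pair) and facial control (auxiliary). Because the auxiliary is still present in 9, minor diastereomers can be removed by chromatography before C6 is erased.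

Step 5
Reactants: 9 cycloadduct
Product: 10 methyl 6β-[(2R,5R)-2,5-diphenylpyrrolidin-1-yl]-10β-methyl-5β-(prop-1-en-2-yl)-8-(tert-butyldimethylsilyloxy)cyclohex-7-ene-10α-carboxylate
Conditions: Cp2Ti(μ-CH2)(μ-Cl)AlMe2, pyridine, THF/PhMe, −40 → 0 °C
Reagents that add atoms: Tebbe reagent Cp2Ti(μ-CH2)(μ-Cl)AlMe2, C[Al-]1(C)C[Ti](C2C=CC=C2)(C2C=CC=C2)[Cl+]1
Why: Tebbe methylenation (titanium methylidene, [2+2] then cycloreversion) is non-basic, so the epimerisable C5 centre α to the ketone is untouched, and the ketone reacts well before the hindered ester.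

Step 6
Reactants: 10 isopropenyl ester
Product: 11 {6β-[(2R,5R)-2,5-diphenylpyrrolidin-1-yl]-10β-methyl-5β-(prop-1-en-2-yl)-8-(tert-butyldimethylsilyloxy)cyclohex-7-en-10α-yl}methanol
Conditions: LiAlH4, THF, 0 °C
Reagents that add atoms: none
Why: Hydride reduction of the ester to the primary alcohol; the silyl enol ether, the amine and the alkene are inert to LiAlH4.

Step 7
Reactants: 11 primary alcohol
Product: 12 6β-[(2R,5R)-2,5-diphenylpyrrolidin-1-yl]-10β-methyl-5β-(prop-1-en-2-yl)-8-(tert-butyldimethylsilyloxy)cyclohex-7-ene-10α-carbaldehyde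
Conditions: Pr4N[RuO4] (cat.), NMO, 4 Å MS, CH2Cl2, rt
Reagents that add atoms: none
Why: Ley–Griffith oxidation under neutral conditions spares the silyl enol ether and the tertiary amine and gives a non-enolisable aldehyde.

Step 8
Reactants: 12 aldehyde
Product: 13 (2R,5R)-1-[10α-ethenyl-10β-methyl-5β-(prop-1-en-2-yl)-8-(tert-butyldimethylsilyloxy)cyclohex-7-en-6β-yl]-2,5-diphenylpyrrolidine
Conditions: Ph3PCH3Br, KOtBu, THF, 0 °C → rt
Reagents that add atoms: methyltriphenylphosphonium bromide, C[P+](c1ccccc1)(c1ccccc1)c1ccccc1.[Br-]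
Why: Wittig methylenation of the neopentyl, non-enolisable aldehyde installs the C10 vinyl group while no other carbonyl is present.

Step 9
Reactants: 13 silyl enol ether
Product: 15 (4R,5R)-5-ethenyl-5-methyl-4-(prop-1-en-2-yl)cyclohex-2-en-1-one, via β-amino ketone 14 (not isolated)
Conditions: HF (48% aq.), MeCN, 0 °C → rt; then aq. NaHCO3
Reagents that add atoms: none
Why: Acid hydrolysis of the silyl enol ether followed by β-elimination of the protonated amine (E1cB type) unmasks the C8 enone and returns the auxiliary 5 for reuse.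

Step 10
Reactants: 15 enone
Product: 16 6α,7α-epoxide of 15, (ring A locants) 6α,7α-epoxy-10α-ethenyl-10β-methyl-5β-(prop-1-en-2-yl)cyclohexan-8-one
Conditions: H2O2 (30% aq.), NaOH, MeOH, −10 → 0 °C
Reagents that add atoms: hydrogen peroxide, OO
Why: Weitz–Scheffer nucleophilic epoxidation touches only the enone, and hydroperoxide adds to C6 on the α face, anti to the β isopropenyl group on C5 and the β methyl on C10, which sets the C6 oxygen.

Step 11
Reactants: 16 epoxy ketone
Product: 18 (1R,5R,6R)-5-ethenyl-5-methyl-6-(prop-1-en-2-yl)cyclohex-2-en-1-ol, via epoxy hydrazone 17 (not isolated)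
Conditions: N2H4·H2O, AcOH (cat.), MeOH, 0 °C → rt
Reagents that add atoms: none
Why: Wharton transposition (hydrazone, epoxide opening to an alkenyl diazene, loss of N2) leaves the C6–O bond intact, so the 6α-hydroxyl is retained and the alkene lands at C7=C8.

Step 12
Reactants: 18 allylic alcohol; 19 ethyl prop-1-enyl ether (E/Z mixture)
Product: 20 6α-O-(2-bromo-1-ethoxypropyl) ether of 18 (mixture at the two side-chain centres)
Conditions: NBS, CH2Cl2, −40 → 0 °C
Reagents that add atoms: N-bromosuccinimide, O=C1CCC(=O)N1Br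
Why: Ueno–Stork bromoacetalisation: NBS brominates the far more electron-rich enol ether and the C6 alcohol captures the bromo-oxocarbenium ion; both new centres are erased later (C12 becomes the carbonyl, C11 an enolate).

Step 13
Reactants: 20 bromoacetal
Product: 21 hydroxy acetal, cis-fused 12-ethoxy-11-methyl tetrahydrofuran (C6α–O, C7α–C11) on ring A with 8β-OH, 10α-ethenyl, 10β-methyl and 5β-(prop-1-en-2-yl)
Conditions: Co(salen) (10 mol %), NaBH4, NaOH (aq.), EtOH, air, 40 °C
Reagents that add atoms: dioxygen, O=O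
Why: Cobalt-mediated oxygenative Ueno–Stork radical cyclisation: monovalent cobalt generated by NaBH4 releases the C11 radical, 5-exo-trig closure onto C7 must occur on the α face where the C6–O tether lies (cis fusion, sets C7), and the C8 radical should be captured by O2 on the β face anti to the new C7–C11 bond before borohydride reduces the peroxide to the alcohol (sets C8).

Step 14
Reactants: 21 hydroxy acetal
Product: 22 8β-tert-butyldimethylsilyl ether of 21
Conditions: TBSCl, imidazole, DMF, rt
Reagents that add atoms: tert-butyldimethylsilyl chloride, C[Si](C)(Cl)C(C)(C)C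
Why: Standard silylation of the secondary alcohol under conditions that leave the mixed acetal intact; the ether shields C8–OH through the oxidation and enolate steps.

Step 15
Reactants: 22 silyl ether acetal
Product: 24 cis-fused 6α,12-lactone with 11-methyl (both C11 epimers) and 8β-OTBS, via lactol 23 (not isolated)
Conditions: CrO3, H2SO4, H2O, acetone, 0 °C
Reagents that add atoms: water, O
Why: Jones oxidation hydrolyses the ethyl acetal to the lactol and oxidises it to the γ-lactone in one operation; the isolated alkenes and the secondary silyl ether tolerate brief exposure at 0 °C.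

Step 16
Reactants: 24 lactone
Product: 26 11-hydroxy-11-methyl lactone (hydroxyl on the convex face, methyl on the concave face), 8β-OTBS, via potassium enolate 25 (not isolated)
Conditions: KN(SiMe3)2, THF, −78 °C; then 2-(phenylsulfonyl)-3-phenyloxaziridine, −78 °C; aq. NH4Cl
Reagents that add atoms: 2-(phenylsulfonyl)-3-phenyloxaziridine, O=S(=O)(c1ccccc1)N1OC1c1ccccc1
Why: Davis oxidation of the lactone enolate: the planar C11 of the cis-fused bicycle is attacked on its convex face (the face of H-6 and H-7, away from ring A), so the hydroxyl ends up exo and the methyl endo as in the target, and both C11 epimers of 24 converge.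

Step 17
Reactants: 26 tertiary alcohol; 27 angelic anhydride, (Z)-2-methylbut-2-enoic anhydride
Product: 29 11-O-[(Z)-2-methylbut-2-enoyl] ester of 26, via lithium alkoxide 28 (not isolated)
Conditions: LiN(SiMe3)2, THF, −78 °C; then 27, −78 → 0 °C
Reagents that add atoms: none
Why: Acylation of the pre-formed tertiary lithium alkoxide by the anhydride needs no nucleophilic catalyst and no heat, which is what keeps the (Z) geometry from isomerising to the tiglate; C11 is not touched.

Step 18
Reactants: 29 angelate silyl ether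
Product: 30 8β-alcohol (11-O-angeloyl lactone)
Conditions: HF·pyridine, THF, 0 °C → rt
Reagents that add atoms: none
Why: Acidic fluoride desilylation frees the C8 hydroxyl without generating an alkoxide, so the C11 ester cannot migrate to C8.

Step 19
Reactants: 30 secondary alcohol
Product: 31 CNP0140071.1
Conditions: Ac2O, DMAP (cat.), pyridine, CH2Cl2, rt
Reagents that add atoms: acetic anhydride, CC(=O)OC(C)=O
Why: DMAP-catalysed acetylation of the only free hydroxyl completes the target with all stereocentres already in place.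

**Compound list**

1 | methyl pyruvate | CC(=O)C(=O)OC | starting material
2 | 1-(triphenylphosphoranylidene)propan-2-one | CC(=O)C=P(c1ccccc1)(c1ccccc1)c1ccccc1 | starting material
3 | methyl (E)-2-methyl-4-oxopent-2-enoate | COC(=O)/C(C)=C/C(C)=O | intermediate
4 | (E)-4-methoxybut-3-en-2-one | CO/C=C/C(C)=O | starting material
5 | (2R,5R)-2,5-diphenylpyrrolidine | N1[C@@H](c2ccccc2)CC[C@@H]1c1ccccc1 | starting material
6 | (E)-4-[(2R,5R)-2,5-diphenylpyrrolidin-1-yl]but-3-en-2-one | CC(=O)/C=C/N1[C@@H](c2ccccc2)CC[C@@H]1c1ccccc1 | intermediate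
7 | potassium dienolate of 6 (formed in the flask) | [K+].C=C([O-])/C=C/N1[C@@H](c2ccccc2)CC[C@@H]1c1ccccc1 | intermediate
8 | 1-[(2R,5R)-2,5-diphenylpyrrolidin-1-yl]-3-(tert-butyldimethylsilyloxy)buta-1,3-diene | C=C(O[Si](C)(C)C(C)(C)C)/C=C/N1[C@@H](c2ccccc2)CC[C@@H]1c1ccccc1 | intermediate
9 | cycloadduct, 5β-acetyl, 6β-amino, 10β-methyl, 10α-CO2Me, C7=C8 silyl enol ether | COC(=O)[C@@]1(C)CC(O[Si](C)(C)C(C)(C)C)=C[C@H](N2[C@@H](c3ccccc3)CC[C@@H]2c2ccccc2)[C@@H]1C(C)=O | intermediate
10 | 5β-isopropenyl ester | COC(=O)[C@@]1(C)CC(O[Si](C)(C)C(C)(C)C)=C[C@H](N2[C@@H](c3ccccc3)CC[C@@H]2c2ccccc2)[C@@H]1C(C)=C | intermediate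
11 | 10α-hydroxymethyl compound | OC[C@@]1(C)CC(O[Si](C)(C)C(C)(C)C)=C[C@H](N2[C@@H](c3ccccc3)CC[C@@H]2c2ccccc2)[C@@H]1C(C)=C | intermediate
12 | 10α-carbaldehyde | O=C[C@@]1(C)CC(O[Si](C)(C)C(C)(C)C)=C[C@H](N2[C@@H](c3ccccc3)CC[C@@H]2c2ccccc2)[C@@H]1C(C)=C | intermediate
13 | 10α-vinyl silyl enol ether | C=C[C@@]1(C)CC(O[Si](C)(C)C(C)(C)C)=C[C@H](N2[C@@H](c3ccccc3)CC[C@@H]2c2ccccc2)[C@@H]1C(C)=C | intermediate
14 | β-amino ketone (formed in the flask) | C=C[C@@]1(C)CC(=O)C[C@H](N2[C@@H](c3ccccc3)CC[C@@H]2c2ccccc2)[C@@H]1C(C)=C | intermediate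
15 | (4R,5R)-5-ethenyl-5-methyl-4-(prop-1-en-2-yl)cyclohex-2-en-1-one | C=C[C@@]1(C)CC(=O)C=C[C@@H]1C(C)=C | intermediate
16 | 6α,7α-epoxy ketone | C=C[C@@]1(C)CC(=O)[C@H]2O[C@H]2[C@@H]1C(C)=C | intermediate
17 | hydrazone of 16 (formed in the flask) | C=C[C@@]1(C)CC(=NN)[C@H]2O[C@H]2[C@@H]1C(C)=C | intermediate
18 | (1R,5R,6R)-5-ethenyl-5-methyl-6-(prop-1-en-2-yl)cyclohex-2-en-1-ol | C=C[C@@]1(C)CC=C[C@@H](O)[C@@H]1C(C)=C | intermediate
19 | ethyl prop-1-enyl ether | CCOC=CC | starting material
20 | 6α-O-(2-bromo-1-ethoxypropyl) ether of 18 | C=C[C@@]1(C)CC=C[C@@H](OC(OCC)C(C)Br)[C@@H]1C(C)=C | intermediate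
21 | cis-fused 12-ethoxy acetal, 8β-OH | C=C[C@@]1(C)C[C@H](O)[C@@H]2[C@@H](OC(OCC)C2C)[C@@H]1C(C)=C | intermediate
22 | cis-fused 12-ethoxy acetal, 8β-OTBS | C=C[C@@]1(C)C[C@H](O[Si](C)(C)C(C)(C)C)[C@@H]2[C@@H](OC(OCC)C2C)[C@@H]1C(C)=C | intermediate
23 | lactol (formed in the flask) | C=C[C@@]1(C)C[C@H](O[Si](C)(C)C(C)(C)C)[C@@H]2[C@@H](OC(O)C2C)[C@@H]1C(C)=C | intermediate
24 | cis-fused 11-methyl lactone, 8β-OTBS | C=C[C@@]1(C)C[C@H](O[Si](C)(C)C(C)(C)C)[C@@H]2[C@@H](OC(=O)C2C)[C@@H]1C(C)=C | intermediate
25 | potassium enolate of 24 (formed in the flask) | [K+].C=C[C@@]1(C)C[C@H](O[Si](C)(C)C(C)(C)C)[C@@H]2[C@@H](OC([O-])=C2C)[C@@H]1C(C)=C | intermediate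
26 | 11-hydroxy-11-methyl lactone, 8β-OTBS | C=C[C@@]1(C)C[C@H](O[Si](C)(C)C(C)(C)C)[C@@H]2[C@@H](OC(=O)[C@@]2(C)O)[C@@H]1C(C)=C | intermediate
27 | angelic anhydride, (Z)-2-methylbut-2-enoic anhydride | C/C=C(/C)C(=O)OC(=O)/C(C)=C\C | starting material
28 | lithium alkoxide of 26 (formed in the flask) | [Li+].C=C[C@@]1(C)C[C@H](O[Si](C)(C)C(C)(C)C)[C@@H]2[C@@H](OC(=O)[C@@]2(C)[O-])[C@@H]1C(C)=C | intermediate
29 | 11-O-angeloyl lactone, 8β-OTBS | C=C[C@@]1(C)C[C@H](O[Si](C)(C)C(C)(C)C)[C@@H]2[C@@H](OC(=O)[C@@]2(C)OC(=O)/C(C)=C\C)[C@@H]1C(C)=C | intermediate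
30 | 11-O-angeloyl lactone, 8β-OH | C=C[C@@]1(C)C[C@H](O)[C@@H]2[C@@H](OC(=O)[C@@]2(C)OC(=O)/C(C)=C\C)[C@@H]1C(C)=C | intermediate
31 | CNP0140071.1: cis-fused 6α,12-lactone with 8β-acetoxy, 10β-methyl, 10α-vinyl, 5β-isopropenyl, C11 methyl on the concave face and C11 (Z)-2-methylbut-2-enoyloxy on the convex face | C=C[C@@]1(C)C[C@H](OC(C)=O)[C@@H]2[C@@H](OC(=O)[C@@]2(C)OC(=O)/C(C)=C\C)[C@@H]1C(=C)C | target

**Step count and risks**

Total: 19 steps. Longest linear sequence: 18 steps (steps 2–19, from 4 and 5 to 31).

Steps most likely to fail: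

Step 4. Regiocontrol may erode, with C9 bonding to the less hindered C5 and not to the fully substituted C10, or endo control may erode, with ester-endo addition giving the enantiomeric C5/C10 pair. The fallback sets out from diene 8 and replaces the ketone by a stronger, smaller directing group. Cycloaddition of 8 with methyl (E)-2-methyl-4-oxobut-2-enoate F1 should give the aldehyde cycloadduct F2 with C9 bonded to C10 and the formyl group endo. Addition of MeMgBr at −78 °C gives the carbinol F3 as a mixture at the new carbinol carbon. Oxidation with Pr4N[RuO4] and NMO comes back to 9.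

Step 13. Oxygen may be delivered to the α face of the C8 radical (cis to the new ring), or to the radical before it has cyclised, so that the 8α epimer dominates. The fallback sets out from 20 and sets C8 by SN2 inversion and not by radical capture. The same cyclisation gives the C8 epimer of 21 F4, which is isolated. Mitsunobu reaction with 4-nitrobenzoic acid, PPh3 and diisopropyl azodicarboxylate gives the inverted 8β 4-nitrobenzoate F5. Methanolysis with K2CO3 in MeOH comes back to 21.

Step 17. Acylation of the hindered tertiary alkoxide may be sluggish, and forcing it may isomerise the (Z)-acyl group to the (E) tiglate. The fallback sets out from 26 and builds the alkene on the ester. Esterification with 2-[bis(2,2,2-trifluoroethoxy)phosphoryl]propanoic acid (DCC, DMAP) gives the phosphonate ester F6. Still–Gennari olefination with acetaldehyde (KN(SiMe3)2, 18-crown-6, THF, −78 °C) forms the (Z)-2-methylbut-2-enoate and comes back to 29.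

Further compounds
F1 | step 4 | methyl (E)-2-methyl-4-oxobut-2-enoate | COC(=O)/C(C)=C/C=O
F2 | step 4 | aldehyde cycloadduct (5β-formyl analogue of 9) | COC(=O)[C@@]1(C)CC(O[Si](C)(C)C(C)(C)C)=C[C@H](N2[C@@H](c3ccccc3)CC[C@@H]2c2ccccc2)[C@@H]1C=O
F3 | step 4 | carbinol (5β-(1-hydroxyethyl) analogue of 9) | COC(=O)[C@@]1(C)CC(O[Si](C)(C)C(C)(C)C)=C[C@H](N2[C@@H](c3ccccc3)CC[C@@H]2c2ccccc2)[C@@H]1C(C)O
F4 | step 13 | C8 epimer of 21 (8α-OH) | C=C[C@@]1(C)C[C@@H](O)[C@@H]2[C@@H](OC(OCC)C2C)[C@@H]1C(C)=C
F5 | step 13 | 8β 4-nitrobenzoate of 21 | C=C[C@@]1(C)C[C@H](OC(=O)c3ccc(cc3)[N+](=O)[O-])[C@@H]2[C@@H](OC(OCC)C2C)[C@@H]1C(C)=C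
F6 | step 17 | 11-O-{2-[bis(2,2,2-trifluoroethoxy)phosphoryl]propanoyl} ester of 26 | C=C[C@@]1(C)C[C@H](O[Si](C)(C)C(C)(C)C)[C@@H]2[C@@H](OC(=O)[C@@]2(C)OC(=O)C(C)P(=O)(OCC(F)(F)F)OCC(F)(F)F)[C@@H]1C(C)=C
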